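**A direct plan and its weak points**

A direct plan would benzylate three of the four phenols of the parent dihydrochalcone to the tribenzyl ether A1 and iodinate ring A beside the last, chelated hydroxyl to the aryl iodide A2. A Suzuki coupling would then turn A2 into the 1-phenylethenyl compound A3, an enantioselective palladium hydride cyclocarbonylation of A3 would close the benzylated lactone A4, and debenzylation of A4 would end the plan. Its weakest steps would be:
- The cyclocarbonylation of A3 that sets C4: it is unknown for 1,1-diarylethenes, the hydride insertion that defines C4 would be reversible, and the hydrogen needed for the hydride could saturate the alkene.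
- The iodination that gives A2: both free C–H positions of ring A in A1 are doubly oxygen-activated, so a mixture of iodides would be likely.
- The tri-benzylation and the halogen detour: three ethers and an iodine atom would be put on and removed, and only two of five steps would make bonds of the target.

**Retrosynthetic overview**

- Disconnection: C4–C4a and O1–C2 are cut together. The lactone ring is read as a cinnamoyl unit (C2–C3–C4 with its phenyl) laid across the acylphloroglucinol ring A of phloretin, between a ring carbon and the hydroxyl ortho to the C8 ketone.
- Key step: a chiral triazolylidene turns phenylpropiolaldehyde into a cinnamoyl azolium. Ring A attacks it through carbon (C4–C4a, sets 4R), then the neighbouring hydroxyl closes the lactone (O1–C2). Rings A and B come intact from phloretin, and the lactone is the only ring made.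
- Regiocontrol by symmetry: one benzyl ether on the oxygen para to the ketone (O4' of phloretin, later O5) makes the two remaining ring A hydroxyls and the two ring A C–H positions equivalent. Only the 8-acyl lactone can then form; left free, this most acidic hydroxyl would compete for the acyl group and lead to the 6-acyl isomer.
- The design needs no halogenation, cross-coupling or carbonylation, uses one benzyl group instead of three, sets C4 in a C–C bond formation of a precedented catalyst class, and takes three steps.

Key step: step 2

Assumption: the (5aR,10bS) antipode of the aminoindanol-derived triazolium salt is taken to leave the Re face of C-β of the cinnamoyl azolium open; both antipodes are commercial, so the other one would be used if the sense were the reverse.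

**Route**

Step 1
Reactants: 1 phloretin; 2 benzyl bromide
Product: 3 1-[4-(benzyloxy)-2,6-dihydroxyphenyl]-3-(4-hydroxyphenyl)propan-1-one (4'-O-benzylphloretin)
Conditions: BnBr (1.05 equiv), CsHCO3 (1.3 equiv), MeCN, 60 °C
Reagents that add atoms: benzyl bromide (2), BrCc1ccccc1
Why: Williamson etherification under acidity control, in which hydrogen carbonate deprotonates only the hydroxyl para to the ketone (a vinylogous carboxylic acid, pKa about 7) while the two ortho hydroxyls and the ring B phenol (pKa about 10) stay protonated, so that one benzyl group should go to O4' alone, as in the hydrogen carbonate mediated 4-O-alkylation of 2,4-dihydroxyaryl ketones, with O- favoured over C-alkylation in the polar aprotic solvent.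

Step 2
Reactants: 3 1-[4-(benzyloxy)-2,6-dihydroxyphenyl]-3-(4-hydroxyphenyl)propan-1-one; 4 3-phenylprop-2-ynal
Product: 5 (4R)-5-(benzyloxy)-7-hydroxy-8-[3-(4-hydroxyphenyl)propanoyl]-4-phenyl-3,4-dihydro-2H-chromen-2-one
Conditions: 4 (1.2 equiv), (5aR,10bS)-2-(2,4,6-trimethylphenyl)-5a,10b-dihydro-4H,6H-indeno[2,1-b][1,2,4]triazolo[4,3-d][1,4]oxazin-2-ium chloride (10 mol %), no added base, toluene/THF (4:1), 40 °C
Reagents that add atoms: 3-phenylprop-2-ynal (4), O=CC#Cc1ccccc1
Why: The carbene adds to the aldehyde of 4 and proton transfer through the allenol gives the catalyst-bound (E)-cinnamoyl azolium by internal redox, to which the vinylogous-acid ring A of 3 adds through the ring carbon next to a free hydroxyl (by conjugate addition, or by 1,2-addition and [3,3] shift) to form C4–C4a; tautomerisation gives the saturated acyl azolium, which that hydroxyl captures (O1–C2) with release of the carbene, so that nothing is set free. The closest known reaction type is the carbene-catalysed [3+3] annulation of ynals or enals with naphthols, kojic acids and 1,3-dicarbonyl enols to 4-aryl-3,4-dihydropyran-2-ones and benzo-fused dihydrocoumarins. The lactone ring closes by 6-exo-trig acyl substitution at the acyl azolium carbon after the intermolecular C–C bond has been made. C4 is set in the C–C bond formation by the aminoindanol backbone of the catalyst, which shields one face of the planar acyl azolium so that ring A attacks the Re face of C-β, and this corresponds to 4R. The step needs C- over O-acylation and one lactone constitution only: the benzyl ether on O4' leaves two equivalent hydroxyls and two equivalent ring carbons, so that every productive path gives the 8-acyl lactone, the lactone formed deactivates ring A against a second annulation, and without added base the less acidic ring B phenol should not be acylated at a competitive rate.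

Step 3
Reactants: 5 (4R)-5-(benzyloxy)-7-hydroxy-8-[3-(4-hydroxyphenyl)propanoyl]-4-phenyl-3,4-dihydro-2H-chromen-2-one
Product: 6 (4R)-5,7-dihydroxy-8-[3-(4-hydroxyphenyl)propanoyl]-4-phenyl-3,4-dihydro-2H-chromen-2-one
Conditions: H2 (1 atm), Pd/C (10 wt % Pd), EtOAc, 25 °C
Reagents that add atoms: none
Why: Catalytic hydrogenolysis of the single aryl benzyl ether, in which C4 carries no heteroatom and is neither cleaved nor epimerised, and the aryl lactone and the chelated aryl ketone persist in a neutral aprotic solvent at ambient pressure, so that the 4R configuration is carried into the target and the lactone has no acid or base with which to change its place.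

**Compound list**

1 | phloretin, 3-(4-hydroxyphenyl)-1-(2,4,6-trihydroxyphenyl)propan-1-one | O=C(CCc1ccc(O)cc1)c1c(O)cc(O)cc1O | starting material
2 | benzyl bromide | BrCc1ccccc1 | starting material
3 | 1-[4-(benzyloxy)-2,6-dihydroxyphenyl]-3-(4-hydroxyphenyl)propan-1-one (4'-O-benzylphloretin) | O=C(CCc1ccc(O)cc1)c1c(O)cc(OCc2ccccc2)cc1O | intermediate
4 | 3-phenylprop-2-ynal | O=CC#Cc1ccccc1 | starting material
5 | (4R)-5-(benzyloxy)-7-hydroxy-8-[3-(4-hydroxyphenyl)propanoyl]-4-phenyl-3,4-dihydro-2H-chromen-2-one | O=C1C[C@H](c2ccccc2)c2c(OCc3ccccc3)cc(O)c(C(=O)CCc3ccc(O)cc3)c2O1 | intermediate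
6 | (4R)-5,7-dihydroxy-8-[3-(4-hydroxyphenyl)propanoyl]-4-phenyl-3,4-dihydro-2H-chromen-2-one | O=C1C[C@H](c2ccccc2)c2c(O)cc(O)c(C(=O)CCc3ccc(O)cc3)c2O1 | target

**Step count and risks**

Total step count: 3. Longest linear sequence: 3.

Steps most likely to fail:

1. Step 2 (key step). The acyl azolium may be consumed by O-acylation of the ring B phenol or of a ring A oxygen without C–C bond formation, carbon attack by the acyl-deactivated, hydrogen-bonded ring A may be slow, or the facial discrimination at C-β may be insufficient. The fallback sets out from 3 and comes back at 5, and it uses iminium catalysis instead of acyl transfer, so that no acyl donor is present. With (E)-cinnamaldehyde, (R)-α,α-diphenylprolinol trimethylsilyl ether (20 mol %) and PhCO2H (20 mol %) in toluene at 0 °C, ring A should add to the Re face of the iminium β-carbon (Friedel–Crafts alkylation), and the neighbouring hydroxyl should close the hemiacetal; the antipode of the amine would be used if the facial sense were the reverse. This would give the lactol 1-[(4R)-5-(benzyloxy)-2,7-dihydroxy-4-phenyl-3,4-dihydro-2H-chromen-8-yl]-3-(4-hydroxyphenyl)propan-1-one F1 as a mixture of C2 epimers. Oxidation of the lactol with [C5H5NH][CrO3Cl] buffered with NaOAc in CH2Cl2 at 25 °C would give 5.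

2. Step 1. Alkylation may run on to an ortho hydroxyl or to the ring B phenol, or the ambident phloroglucinol anion may be benzylated at carbon. The fallback sets out from 2 and comes back at 3, and it uses commercial naringenin (the flavanone isomer of the chalcone of 1) in place of 1. Its pyranone ring ties up one ortho oxygen and the other is firmly chelated, so that benzylation with 2 and CsHCO3 in MeCN can only reach the acidic 7-hydroxyl. This would give 7-(benzyloxy)-5-hydroxy-2-(4-hydroxyphenyl)-2,3-dihydro-4H-chromen-4-one F2, used as the racemate. Alkaline ring opening (KOH aq., 25 °C) would give the chalcone (E)-1-[4-(benzyloxy)-2,6-dihydroxyphenyl]-3-(4-hydroxyphenyl)prop-2-en-1-one F3 as its potassium salt, which would not be isolated. Hydrogenation of its C=C bond in the same pot (H2 1 atm, Raney Ni, 25 °C; the aryl benzyl ether is expected to persist over nickel at ambient pressure), followed by acidification, would give 3.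

3. Step 3. Hydrogenolysis of the benzyl ether on O5, which lies peri to the C4 phenyl group, may stall, and forcing it may start reduction of the aryl ketone or, with a protic co-solvent, opening of the lactone. The fallback sets out from 5 and comes back at 6 without a new compound: a non-reductive Lewis acid cleavage with BCl3 (3 equiv) and pentamethylbenzene (5 equiv) as cation scavenger in CH2Cl2 at −78 °C, followed by cold aqueous work-up.

**Further compounds**

F1 | step 2 | 1-[(4R)-5-(benzyloxy)-2,7-dihydroxy-4-phenyl-3,4-dihydro-2H-chromen-8-yl]-3-(4-hydroxyphenyl)propan-1-one (lactol, both C2 epimers) | OC1C[C@H](c2ccccc2)c2c(OCc3ccccc3)cc(O)c(C(=O)CCc3ccc(O)cc3)c2O1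
F2 | step 1 | 7-(benzyloxy)-5-hydroxy-2-(4-hydroxyphenyl)-2,3-dihydro-4H-chromen-4-one (racemic) | O=C1CC(c2ccc(O)cc2)Oc2cc(OCc3ccccc3)cc(O)c12
F3 | step 1 | (E)-1-[4-(benzyloxy)-2,6-dihydroxyphenyl]-3-(4-hydroxyphenyl)prop-2-en-1-one | O=C(/C=C/c1ccc(O)cc1)c1c(O)cc(OCc2ccccc2)cc1O
F0 | step 3 | none | none
A1 | direct plan | 1-[2,4-bis(benzyloxy)-6-hydroxyphenyl]-3-[4-(benzyloxy)phenyl]propan-1-one | O=C(CCc1ccc(OCc2ccccc2)cc1)c1c(O)cc(OCc2ccccc2)cc1OCc1ccccc1
A2 | direct plan | 1-[4,6-bis(benzyloxy)-2-hydroxy-3-iodophenyl]-3-[4-(benzyloxy)phenyl]propan-1-one | O=C(CCc1ccc(OCc2ccccc2)cc1)c1c(O)c(I)c(OCc2ccccc2)cc1OCc1ccccc1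
A3 | direct plan | 1-[4,6-bis(benzyloxy)-2-hydroxy-3-(1-phenylethenyl)phenyl]-3-[4-(benzyloxy)phenyl]propan-1-one | C=C(c1ccccc1)c1c(OCc2ccccc2)cc(OCc2ccccc2)c(C(=O)CCc2ccc(OCc3ccccc3)cc2)c1O
A4 | direct plan | (4R)-5,7-bis(benzyloxy)-8-{3-[4-(benzyloxy)phenyl]propanoyl}-4-phenyl-3,4-dihydro-2H-chromen-2-one | O=C1C[C@H](c2ccccc2)c2c(OCc3ccccc3)cc(OCc3ccccc3)c(C(=O)CCc3ccc(OCc4ccccc4)cc3)c2O1
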